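## Retrosynthetic overview

- The C5 propenyl group is cut first. It comes from a final Suzuki coupling of a 5-bromo-dihydrobenzofuran with (E)-propenylboronic acid.
- The O1–C2 bond is cut next. The dihydrofuran ring closes by acid cyclodehydration of a phenol/benzylic alcohol pair, which places C2 trans to C3.
- Both oxygens of that pair come from oxidation of a benzo-fused borolane. The borolane forms in one flask from syringyl-lithium, a chiral (E)-propenylboronate and 5-bromo-3-methoxybenzyne. C3–C3a bond formation triggers a 1,2-aryl shift from B to C2, and the diol on boron sets C3.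
- Building blocks: the aryne precursor from catechol, the aryl bromide from 4-bromophenol, and propenylboronic acid, which is used twice.
- Ring order: both arenes are bought, the transient borolane ring forms first, and the dihydrofuran ring forms second.

The enantiomer of the diol on boron is chosen by experiment to deliver the (S) geometry at the methyl-bearing carbon of 15. Both enantiomers are equally available.

## Route

Step 1
Reactants: 1 catechol
Product: 2 guaiacol (2-methoxyphenol)
Conditions: MeI (1.0 equiv), K2CO3 (1.0 equiv), acetone, reflux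
Reagents that add atoms: iodomethane, CI
Why: Williamson mono-O-methylation of a symmetrical diol with one equivalent of electrophile, with veratrole removed by base extraction and catechol by distillation.

Step 2
Reactants: 2 guaiacol
Product: 3 4,6-dibromo-2-methoxyphenol
Conditions: NBS (2.05 equiv), MeCN, 0 °C to rt
Reagents that add atoms: N-bromosuccinimide, O=C1CCC(=O)N1Br
Why: Electrophilic aromatic bromination in which the free OH, the stronger donor, directs first to its para position and then to its open ortho position.

Step 3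
Reactants: 3 4,6-dibromo-2-methoxyphenol
Product: 4 2,4-dibromo-6-methoxyphenyl trifluoromethanesulfonate
Conditions: Tf2O, pyridine, CH2Cl2, 0 °C
Reagents that add atoms: triflic anhydride, O=S(=O)(OS(=O)(=O)C(F)(F)F)C(F)(F)F
Why: O-sulfonylation of an acidic phenol, which places a leaving group next to a C–Br bond and so gives an aryne precursor by 1,2-elimination.

Step 4
Reactants: 5 4-bromophenol
Product: 6 4-bromo-2,6-diiodophenol
Conditions: NIS (2.1 equiv), TsOH (cat.), MeCN, rt
Reagents that add atoms: N-iodosuccinimide, O=C1CCC(=O)N1I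
Why: Electrophilic aromatic iodination at the two free ortho positions of the phenol, the para position being blocked by bromine.

Step 5
Reactants: 6 4-bromo-2,6-diiodophenol
Product: 7 5-bromo-1,3-diiodo-2-(methoxymethoxy)benzene
Conditions: NaH, MOMCl, THF/DMF, 0 °C to rt
Reagents that add atoms: chloromethyl methyl ether, COCCl
Why: Williamson-type O-alkylation of the phenoxide gives an acetal that tolerates organolithiums, base and peroxide and is removed by acid.

Step 6
Reactants: 7 5-bromo-1,3-diiodo-2-(methoxymethoxy)benzene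
Product: 8 5-bromo-1,3-dimethoxy-2-(methoxymethoxy)benzene
Conditions: CuI (10 mol %), 1,10-phenanthroline (20 mol %), Cs2CO3, MeOH/toluene, 100 °C (sealed)
Reagents that add atoms: methanol, CO
Why: Ullmann-type copper-catalysed C–O coupling, in which aryl iodides react much faster than aryl bromides, so both C–I bonds are replaced and C–Br is kept.

Step 7
Reactants: 9 (E)-prop-1-en-1-ylboronic acid
Product: 10 trans-4,5-dicyclohexyl-2-[(E)-prop-1-en-1-yl]-1,3,2-dioxaborolane
Conditions: threo-1,2-dicyclohexylethane-1,2-diol (enantiomer giving (1S,2S)-15 in step 8), 4 Å MS, Et2O, rt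
Reagents that add atoms: threo-1,2-dicyclohexylethane-1,2-diol, OC(C1CCCCC1)C(O)C1CCCCC1
Why: Boronic acid–diol condensation driven by removal of water, which touches neither the alkene geometry nor the diol centres.

Step 8
Reactants: 8 5-bromo-1,3-dimethoxy-2-(methoxymethoxy)benzene; 10 trans-4,5-dicyclohexyl-2-[(E)-prop-1-en-1-yl]-1,3,2-dioxaborolane; 4 2,4-dibromo-6-methoxyphenyl trifluoromethanesulfonate
Product: 15 4-bromo-2-{(1S,2S)-1-[3,5-dimethoxy-4-(methoxymethoxy)phenyl]-1-hydroxypropan-2-yl}-6-methoxyphenol, via aryllithium 11 (not isolated), via lithium alkenylarylborate 12 (not isolated), via 5-bromo-3-methoxybenzyne 13 (not isolated), via lithium spiroborate 14 (not isolated)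
Conditions: 8, n-BuLi (1.0 equiv), THF, −78 °C; 10 (1.0 equiv), −78 to 0 °C; 4, then n-BuLi (1.0 equiv, slow addition), −78 °C to rt; NaOH, 30 % H2O2, 0 °C to rt
Reagents that add atoms: hydrogen peroxide, OO; n-butyllithium, [Li]CCCC (lithium only, held in 11, 12 and 14)
Why: Proposed new method: an auxiliary-controlled asymmetric aryne-triggered 1,2-metallate shift, in which Br/Li exchange next to OTf and loss of LiOTf release the polarised aryne 13, the β-carbon of the electron-rich C=C of borate 12 attacks the aryne carbon remote from OMe while the syringyl group shifts from boron to the α-carbon antiperiplanar to the new C–C bond (anti addition to the E-alkene, hence the trans borolane 14 once the aryl anion formed next to OMe closes on boron), the cyclohexyl group of the diol on the alkenyl face of boron blocks one of the two reactive rotamers so that, with the appropriate diol enantiomer, only the alkene face leading to the (S) geometry at the methyl-bearing carbon is open, and NaOH/H2O2 then converts both C–B bonds into C–O bonds with retention; the closest known reaction types are the racemic aryne-triggered annulative 1,2-metallate rearrangement of pinacol vinylboronate complexes and the diol-controlled Matteson homologation.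

Step 9
Reactants: 15 4-bromo-2-{(1S,2S)-1-[3,5-dimethoxy-4-(methoxymethoxy)phenyl]-1-hydroxypropan-2-yl}-6-methoxyphenol
Product: 16 4-[(2S,3S)-5-bromo-7-methoxy-3-methyl-2,3-dihydro-1-benzofuran-2-yl]-2,6-dimethoxyphenol
Conditions: HCl (2 M in MeOH), 40 °C, short reaction time
Reagents that add atoms: none
Why: Acid transacetalises the MOM group away and ionises the electron-rich benzylic alcohol to a syringyl-stabilised cation that the neighbouring phenol traps (intramolecular SN1 etherification), so C2 is set trans to the untouched C3 centre under substrate and thermodynamic control.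

Step 10
Reactants: 16 4-[(2S,3S)-5-bromo-7-methoxy-3-methyl-2,3-dihydro-1-benzofuran-2-yl]-2,6-dimethoxyphenol; 9 (E)-prop-1-en-1-ylboronic acid
Product: 17 odoratisol A, 2,6-dimethoxy-4-{(2S,3S)-7-methoxy-3-methyl-5-[(E)-prop-1-en-1-yl]-2,3-dihydro-1-benzofuran-2-yl}phenol
Conditions: SPhos Pd G3 (2 mol %), K3PO4, THF/H2O, 50 °C
Reagents that add atoms: none
Why: Suzuki–Miyaura coupling of the only C–Br bond, which keeps the E geometry of the alkenylboronic acid, tolerates the free phenol and touches no stereocentre.

## Compound list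

1 | catechol | Oc1ccccc1O | starting material
2 | guaiacol | COc1ccccc1O | intermediate
3 | 4,6-dibromo-2-methoxyphenol | COc1cc(Br)cc(Br)c1O | intermediate
4 | 2,4-dibromo-6-methoxyphenyl trifluoromethanesulfonate | COc1cc(Br)cc(Br)c1OS(=O)(=O)C(F)(F)F | intermediate
5 | 4-bromophenol | Oc1ccc(Br)cc1 | starting material
6 | 4-bromo-2,6-diiodophenol | Oc1c(I)cc(Br)cc1I | intermediate
7 | 5-bromo-1,3-diiodo-2-(methoxymethoxy)benzene | COCOc1c(I)cc(Br)cc1I | intermediate
8 | 5-bromo-1,3-dimethoxy-2-(methoxymethoxy)benzene | COCOc1c(OC)cc(Br)cc1OC | intermediate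
9 | (E)-prop-1-en-1-ylboronic acid | C/C=C/B(O)O | starting material
10 | trans-4,5-dicyclohexyl-2-[(E)-prop-1-en-1-yl]-1,3,2-dioxaborolane (one enantiomer; configuration of the diol not encoded in the SMILES of 10, 12, 14 or the free diol) | C/C=C/B1OC(C2CCCCC2)C(C2CCCCC2)O1 | intermediate
11 | [3,5-dimethoxy-4-(methoxymethoxy)phenyl]lithium | [Li]c1cc(OC)c(OCOC)c(OC)c1 | intermediate
12 | lithium trans-4,5-dicyclohexyl-2-[3,5-dimethoxy-4-(methoxymethoxy)phenyl]-2-[(E)-prop-1-en-1-yl]-1,3,2-dioxaborolan-2-uide | [Li+].C/C=C/[B-]1(c2cc(OC)c(OCOC)c(OC)c2)OC(C2CCCCC2)C(C2CCCCC2)O1 | intermediate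
13 | 5-bromo-3-methoxybenzyne (5-bromo-3-methoxy-1,2-didehydrobenzene) | COC1=CC(Br)=CC#C1 | intermediate
14 | lithium spiroborate of trans-(2S,3R)-5-bromo-2-[3,5-dimethoxy-4-(methoxymethoxy)phenyl]-7-methoxy-3-methyl-2,3-dihydro-1H-1-benzoborole with the threo-diol (same spatial arrangement as 17; the C3 descriptor differs because boron ranks below carbon) | [Li+].COc1cc(Br)cc2c1[B-]1(OC(C3CCCCC3)C(C3CCCCC3)O1)[C@H](c1cc(OC)c(OCOC)c(OC)c1)[C@H]2C | intermediate
15 | 4-bromo-2-{(1S,2S)-1-[3,5-dimethoxy-4-(methoxymethoxy)phenyl]-1-hydroxypropan-2-yl}-6-methoxyphenol | C[C@@H](c1cc(Br)cc(OC)c1O)[C@H](O)c1cc(OC)c(OCOC)c(OC)c1 | intermediate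
16 | 4-[(2S,3S)-5-bromo-7-methoxy-3-methyl-2,3-dihydro-1-benzofuran-2-yl]-2,6-dimethoxyphenol | Brc1cc(OC)c2c(c1)[C@H](C)[C@@H](c1cc(OC)c(O)c(OC)c1)O2 | intermediate
17 | odoratisol A | C/C=C/c1cc(OC)c2c(c1)[C@H](C)[C@@H](c1cc(OC)c(O)c(OC)c1)O2 | target

## Step count and risks

Total step count: 10.
Longest linear sequence: 6 (steps 1–3 or steps 4–6, then steps 8–10).

Steps most likely to fail:

1. Step 8. This is the new reaction, and neither the facial selectivity from the boron-bound diol nor clean capture of the aryne by a β-methyl alkenylborate has been shown.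
   - The fallback is known chemistry: palladium-catalysed enantio- and diastereoselective conjunctive cross-coupling, which is also an anti 1,2-metallate shift. It sets out from 3, 8 and 9 and comes back at 16.
   - Compound 3 is protected (NaH, MOMCl) as 1,5-dibromo-3-methoxy-2-(methoxymethoxy)benzene F1.
   - Chelation-directed Br/Mg exchange of the bromide next to the OMOM group (i-PrMgCl·LiCl, −15 °C), followed by I2, gives 5-bromo-1-iodo-3-methoxy-2-(methoxymethoxy)benzene F2.
   - Compound 9 is condensed with cis-1,2-dimethylacenaphthylene-1,2-diol to give the (E)-propenyl B(mac) ester F3.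
   - Aryllithium 11, made from 8 as before, adds to F3 to give the lithium B(mac) borate F4.
   - F4 couples with F2 at C–I only (Pd(OAc)2, the MandyPhos enantiomer that gives the (S) geometry at the methyl carbon, KOTf, THF, 60 °C). The product is the (1S,2R)-1,2-diarylpropyl B(mac) ester F5.
   - NaOH/H2O2 converts F5 into the bis-MOM (1S,2S)-alcohol F6.
   - HCl/MeOH removes both MOM groups from F6 and closes the ring to 16.

2. Step 6. Hydrodeiodination, or partial attack at C–Br, could spoil the double methoxylation.
   - The fallback sets out from 7 and comes back at 8. It makes the C–O bonds by borylation and oxidation instead of copper coupling.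
   - Iodide-selective Miyaura borylation (Pd(dppf)Cl2, B2pin2, KOAc, dioxane, 80 °C) gives the bis(pinacol boronate) F7.
   - NaOH/H2O2 gives 5-bromo-2-(methoxymethoxy)benzene-1,3-diol F8.
   - MeI/K2CO3 in acetone then gives 8.

3. Step 9. The benzylic cation can lose the C3 proton to give a stilbene, or undergo a hydride shift, and either path erodes the C3 centre. The free syringyl phenol also keeps the ring opening reversible in acid.
   - The fallback sets out from 15 and comes back at 16. It closes the ring under base by halide displacement and separates deprotection from cyclisation.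
   - Appel chlorination of the alcohol (PPh3, CCl4, CH2Cl2, 0 °C; the phenol is left alone) gives the (1R,2S)-benzylic chloride F9.
   - F9 is treated without purification with K2CO3 in acetone. The two inversions add up to retention, and any SN1 leakage also gives trans. The product is the MOM-protected (2S,3S)-5-bromo-dihydrobenzofuran F10.
   - Brief catalytic HCl in MeOH at rt then frees the phenol and gives 16.

## Further compounds

F1 | step 8 | 1,5-dibromo-3-methoxy-2-(methoxymethoxy)benzene | COCOc1c(Br)cc(Br)cc1OC
F2 | step 8 | 5-bromo-1-iodo-3-methoxy-2-(methoxymethoxy)benzene | COCOc1c(I)cc(Br)cc1OC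
F3 | step 8 | (E)-propenyl B(mac) ester (boronic ester of cis-1,2-dimethylacenaphthylene-1,2-diol) | C/C=C/B1O[C@]2(C)c3cccc4cccc(c34)[C@]2(C)O1
F4 | step 8 | lithium B(mac) borate carrying (E)-propenyl and 3,5-dimethoxy-4-(methoxymethoxy)phenyl | [Li+].C/C=C/[B-]1(c2cc(OC)c(OCOC)c(OC)c2)O[C@]2(C)c3cccc4cccc(c34)[C@]2(C)O1
F5 | step 8 | (1S,2R)-2-[5-bromo-3-methoxy-2-(methoxymethoxy)phenyl]-1-[3,5-dimethoxy-4-(methoxymethoxy)phenyl]propyl B(mac) ester | C[C@@H](c1cc(Br)cc(OC)c1OCOC)[C@H](B1O[C@]2(C)c3cccc4cccc(c34)[C@]2(C)O1)c1cc(OC)c(OCOC)c(OC)c1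
F6 | step 8 | (1S,2S)-2-[5-bromo-3-methoxy-2-(methoxymethoxy)phenyl]-1-[3,5-dimethoxy-4-(methoxymethoxy)phenyl]propan-1-ol | C[C@@H](c1cc(Br)cc(OC)c1OCOC)[C@H](O)c1cc(OC)c(OCOC)c(OC)c1
F7 | step 6 | 2,2'-[5-bromo-2-(methoxymethoxy)-1,3-phenylene]bis(4,4,5,5-tetramethyl-1,3,2-dioxaborolane) | COCOc1c(B2OC(C)(C)C(C)(C)O2)cc(Br)cc1B1OC(C)(C)C(C)(C)O1
F8 | step 6 | 5-bromo-2-(methoxymethoxy)benzene-1,3-diol | COCOc1c(O)cc(Br)cc1O
F9 | step 9 | 4-bromo-2-{(1R,2S)-1-chloro-1-[3,5-dimethoxy-4-(methoxymethoxy)phenyl]propan-2-yl}-6-methoxyphenol | C[C@@H](c1cc(Br)cc(OC)c1O)[C@@H](Cl)c1cc(OC)c(OCOC)c(OC)c1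
F10 | step 9 | (2S,3S)-5-bromo-2-[3,5-dimethoxy-4-(methoxymethoxy)phenyl]-7-methoxy-3-methyl-2,3-dihydro-1-benzofuran | Brc1cc(OC)c2c(c1)[C@H](C)[C@@H](c1cc(OC)c(OCOC)c(OC)c1)O2
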